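**Retrosynthetic overview** (oxane numbering: O1, C2 = 4-hydroxyphenyl carbon, C3 = carbinol, C4 = carbon carrying the chalcone ring, C5 = CH2, C6 = arylethyl carbon)
1. Target ⇒ global desilylation of 29 ⇒ C2–aryl bond: the axial 4-oxyphenyl group is delivered from a C3–O–SiMe2–aryl tether to the C2 oxocarbenium ion of ethyl acetal 22.
2. Chalcone ⇒ ortho-lithiation of the phloroglucinol ring and acylation with cinnamic N-methoxy-N-methylamide 17; C3–OH and C4–H ⇒ hydroboration of the C3=C4 bond of dihydropyran 11.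
3. Key disconnection of 11: C5–C6 and O1–C2 together, a hetero-Diels–Alder reaction of aldehyde 4 (O1=C6) with 1-ethoxy-3-aryl-buta-1,3-diene 10 (C2=C3–C4=C5); the ethoxy group at C2 is the activating group and is lost again in step 13.
4. Enabling feature: ring oxygen O1 sits between C6, which carries only H, the C5 methylene and the arylethyl chain (so O1=C6 can be an aldehyde carbonyl), and C2, whose aryl can be attached later at the acetal level; C4 bears its aryl on the inner diene carbon and C5 is an unsubstituted diene terminus.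
5. Ring order: the oxane is the only ring built (step 6); all four benzene rings are bought; diene 10 comes from acetophenone 5 via enol triflate 8 and Suzuki–Miyaura coupling.

Key step: step 6

Assumption: the chromium catalyst from (1R,2S)-1-aminoindan-2-ol is taken to give the (6S) adduct; if the sense of induction is the opposite, the mirror-image catalyst is used and nothing else changes.

Step 1
Reactants: 1 methyl 3-(4-hydroxyphenyl)propanoate
Product: 2 methyl 3-{4-[(triisopropylsilyl)oxy]phenyl}propanoate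
Conditions: TIPSCl, imidazole, DMF, rt
Reagents that add atoms: triisopropylsilyl chloride, CC(C)[Si](Cl)(C(C)C)C(C)C
Why: Imidazole-promoted O-silylation of the phenol; the bulky triisopropylsilyl ether is chosen because it should survive borane, n-BuLi and the acidic removal of the methoxymethyl groups in step 10.

Step 2
Reactants: 2 methyl 3-{4-[(triisopropylsilyl)oxy]phenyl}propanoate
Product: 4 3-{4-[(triisopropylsilyl)oxy]phenyl}propanal, via aluminium hemiacetal 3 (not isolated)
Conditions: iBu2AlH (1.05 equiv), CH2Cl2, −78 °C; then H2O/aq. potassium sodium tartrate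
Reagents that add atoms: none
Why: Partial reduction of a methyl ester with iBu2AlH at −78 °C stops at the tetrahedral aluminium hemiacetal, which collapses to the aldehyde only on work-up.

Step 3
Reactants: 5 1-(2,6-dihydroxy-4-methoxyphenyl)ethanone
Product: 6 1-[4-methoxy-2,6-bis(methoxymethoxy)phenyl]ethanone
Conditions: NaH (2.4 equiv), MOMCl (2.6 equiv), DMF, 0 °C → rt
Reagents that add atoms: chloromethyl methyl ether, COCCl
Why: Williamson-type O-alkylation of both sodium phenoxides; methoxymethyl ethers are used because they tolerate the enolate of step 4 (a silyl ether would migrate from phenol oxygen to enolate oxygen) and direct the lithiation of step 9.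

Step 4
Reactants: 6 1-[4-methoxy-2,6-bis(methoxymethoxy)phenyl]ethanone
Product: 8 1-[4-methoxy-2,6-bis(methoxymethoxy)phenyl]ethenyl trifluoromethanesulfonate, via potassium enolate 7 (not isolated)
Conditions: KN(SiMe3)2, THF, −78 °C; then PhNTf2, −78 → 0 °C
Reagents that add atoms: N-phenylbis(trifluoromethanesulfonimide), O=S(=O)(N(c1ccccc1)S(=O)(=O)C(F)(F)F)C(F)(F)F
Why: Kinetic deprotonation of the methyl ketone and O-sulfonylation of the enolate (enol triflate formation) turn the acetyl group into a 1-arylvinyl electrophile.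

Step 5
Reactants: 8 1-[4-methoxy-2,6-bis(methoxymethoxy)phenyl]ethenyl trifluoromethanesulfonate; 9 2-[(E)-2-ethoxyethenyl]-4,4,5,5-tetramethyl-1,3,2-dioxaborolane
Product: 10 2-[(3E)-4-ethoxybuta-1,3-dien-2-yl]-5-methoxy-1,3-bis(methoxymethoxy)benzene
Conditions: Pd(PPh3)4 (5 mol%), K3PO4, THF/H2O, 50 °C; chromatography on Et3N-deactivated silica
Reagents that add atoms: none
Why: Suzuki–Miyaura coupling of an enol triflate with an alkenylboronate proceeds with retention of the E geometry and gives the 1-ethoxy-3-aryl diene directly.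

Step 6
Reactants: 4 3-{4-[(triisopropylsilyl)oxy]phenyl}propanal; 10 2-[(3E)-4-ethoxybuta-1,3-dien-2-yl]-5-methoxy-1,3-bis(methoxymethoxy)benzene
Product: 11 (2S,6S)-2-ethoxy-4-[4-methoxy-2,6-bis(methoxymethoxy)phenyl]-6-(2-{4-[(triisopropylsilyl)oxy]phenyl}ethyl)-5,6-dihydro-2H-pyran
Conditions: CrCl(L) (5 mol%; L = C27H29NO2, the Schiff-base dianion from 3-(1-adamantyl)-2-hydroxy-5-methylbenzaldehyde and (1R,2S)-1-aminoindan-2-ol; trivalent chromium), 4 Å MS, t-BuOMe (minimal), rt
Reagents that add atoms: none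
Why: The chromium Lewis acid binds the aldehyde oxygen and the s-cis diene adds in a concerted, asynchronous [4+2] cycloaddition in which the CH2 terminus C5, made nucleophilic through the dienyl ether oxygen, bonds to the carbonyl carbon C6 while the carbonyl oxygen O1 closes onto the ethoxy-bearing C2; the closest known reaction type is the hetero-Diels–Alder reaction of 1-alkoxybuta-1,3-dienes with unactivated aliphatic aldehydes under tridentate Schiff-base chromium chloride catalysis. The one ring formed, the dihydropyran that becomes the oxane of the target, is closed as the six-membered ring of this cycloaddition, both bonds in one event, so no separate cyclisation and no competing ring size arise. C6 is set by the catalyst, which shields one face of the bound aldehyde, and C2 by the endo approach, which places the ethoxy group cis to the C6 chain; C2 is a temporary centre whose role is to steer step 7. The step needs regioselectivity (C5 to carbon, C2 to oxygen), endo selectivity and enantioface selectivity: the first is secured by the 1-ethoxy donor, the other two by the catalyst, and the aryl on the inner diene carbon C4 favours the reactive s-cis conformer. The ortho,ortho'-disubstituted aryl should lie perpendicular to the diene and slow the addition, which is why the reaction is run at high concentration.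

Step 7
Reactants: 11 (2S,6S)-2-ethoxy-4-[4-methoxy-2,6-bis(methoxymethoxy)phenyl]-6-(2-{4-[(triisopropylsilyl)oxy]phenyl}ethyl)-5,6-dihydro-2H-pyran
Product: 13 (2S,3S,4S,6S)-2-ethoxy-4-[4-methoxy-2,6-bis(methoxymethoxy)phenyl]-6-(2-{4-[(triisopropylsilyl)oxy]phenyl}ethyl)oxan-3-ol, via alkylborane 12 (not isolated)
Conditions: BH3·THF, THF, 0 °C → rt; then NaOH, H2O2, 0 °C
Reagents that add atoms: hydrogen peroxide, OO
Why: Hydroboration–oxidation: boron and hydrogen add syn, boron to the less substituted C3 (also the carbon next to the electron-withdrawing acetal), from the face opposite to the cis-disposed C2 ethoxy group and C6 chain, so that C3–OH ends trans to the C4 aryl and the C4 aryl cis to the C6 chain (both new centres set by substrate control).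

Step 8
Reactants: 14 4-(methoxymethoxy)benzaldehyde; 15 diethyl {2-[methoxy(methyl)amino]-2-oxoethyl}phosphonate
Product: 17 (2E)-N-methoxy-3-[4-(methoxymethoxy)phenyl]-N-methylprop-2-enamide, via sodium phosphonate carbanion 16 (not isolated)
Conditions: NaH, THF, 0 °C; then 14, 0 °C → rt
Reagents that add atoms: none
Why: Horner–Wadsworth–Emmons olefination with a stabilised phosphonate carbanion gives the E-configured cinnamic N-methoxy-N-methylamide.

Step 9
Reactants: 13 (2S,3S,4S,6S)-2-ethoxy-4-[4-methoxy-2,6-bis(methoxymethoxy)phenyl]-6-(2-{4-[(triisopropylsilyl)oxy]phenyl}ethyl)oxan-3-ol; 17 (2E)-N-methoxy-3-[4-(methoxymethoxy)phenyl]-N-methylprop-2-enamide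
Product: 20 (2E)-1-{3-[(2S,3S,4S,6S)-2-ethoxy-3-hydroxy-6-(2-{4-[(triisopropylsilyl)oxy]phenyl}ethyl)oxan-4-yl]-6-methoxy-2,4-bis(methoxymethoxy)phenyl}-3-[4-(methoxymethoxy)phenyl]prop-2-en-1-one, via dilithio derivative 18 (not isolated), via tetrahedral lithium adduct 19 (not isolated)
Conditions: n-BuLi (2.4 equiv), TMEDA, THF, −20 → 0 °C; then 17 (1.5 equiv), −78 → 0 °C; then H2O
Reagents that add atoms: none
Why: Directed ortho-metalation followed by Weinreb ketone synthesis: after deprotonation of the C3 hydroxyl, the ring position flanked by OMOM and OMe (two equivalent sites on the electron-rich ring) is lithiated and the aryllithium adds 1,2 to the amide, whose chelated tetrahedral adduct releases the E-chalcone on quench without touching a stereocentre.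

Step 10
Reactants: 20 (2E)-1-{3-[(2S,3S,4S,6S)-2-ethoxy-3-hydroxy-6-(2-{4-[(triisopropylsilyl)oxy]phenyl}ethyl)oxan-4-yl]-6-methoxy-2,4-bis(methoxymethoxy)phenyl}-3-[4-(methoxymethoxy)phenyl]prop-2-en-1-one
Product: 21 (2E)-1-{3-[(3S,4S,6S)-2-ethoxy-3-hydroxy-6-(2-{4-[(triisopropylsilyl)oxy]phenyl}ethyl)oxan-4-yl]-2,4-dihydroxy-6-methoxyphenyl}-3-(4-hydroxyphenyl)prop-2-en-1-one (both C2 epimers)
Conditions: HCl (1 M in EtOH), rt
Reagents that add atoms: none
Why: Acid-catalysed solvolysis of the three aryl methoxymethyl ethers in ethanol, where exchange of the C2 ethyl acetal is degenerate and only scrambles the temporary C2 centre, while the aryl triisopropylsilyl ether and the chalcone should persist; the acid step is placed here because the later 4-oxybenzylic C2 ether would not tolerate it.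

Step 11
Reactants: 21 (2E)-1-{3-[(3S,4S,6S)-2-ethoxy-3-hydroxy-6-(2-{4-[(triisopropylsilyl)oxy]phenyl}ethyl)oxan-4-yl]-2,4-dihydroxy-6-methoxyphenyl}-3-(4-hydroxyphenyl)prop-2-en-1-one
Product: 22 (2E)-3-{4-[(tert-butyldimethylsilyl)oxy]phenyl}-1-{4-[(tert-butyldimethylsilyl)oxy]-3-[(3S,4S,6S)-2-ethoxy-3-hydroxy-6-(2-{4-[(triisopropylsilyl)oxy]phenyl}ethyl)oxan-4-yl]-2-hydroxy-6-methoxyphenyl}prop-2-en-1-one (both C2 epimers)
Conditions: TBSCl (2.3 equiv), imidazole, DMF, 0 °C
Reagents that add atoms: tert-butyldimethylsilyl chloride, CC(C)(C)[Si](C)(C)Cl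
Why: Chemoselective silylation: the two accessible acidic phenols should react with TBSCl/imidazole much faster than the hindered secondary C3 hydroxyl and the hydrogen-bonded ortho-acyl phenol, which stay free.

Step 12
Reactants: 23 (4-bromophenoxy)(tert-butyl)dimethylsilane; 24 dichlorodimethylsilane
Product: 26 chloro{4-[(tert-butyldimethylsilyl)oxy]phenyl}dimethylsilane, via arylmagnesium bromide 25 (not isolated)
Conditions: Mg, THF, reflux; then added to Me2SiCl2 (3 equiv), THF, 0 °C → rt; distillation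
Reagents that add atoms: none
Why: Grignard formation and substitution at silicon with excess dichlorodimethylsilane give the monochlorosilane that serves as the aryl-carrying tether.

Step 13
Reactants: 22 (2E)-3-{4-[(tert-butyldimethylsilyl)oxy]phenyl}-1-{4-[(tert-butyldimethylsilyl)oxy]-3-[(3S,4S,6S)-2-ethoxy-3-hydroxy-6-(2-{4-[(triisopropylsilyl)oxy]phenyl}ethyl)oxan-4-yl]-2-hydroxy-6-methoxyphenyl}prop-2-en-1-one; 26 chloro{4-[(tert-butyldimethylsilyl)oxy]phenyl}dimethylsilane
Product: 29 (2E)-3-{4-[(tert-butyldimethylsilyl)oxy]phenyl}-1-{4-[(tert-butyldimethylsilyl)oxy]-3-[(2S,3S,4S,6S)-2-{4-[(tert-butyldimethylsilyl)oxy]phenyl}-3-hydroxy-6-(2-{4-[(triisopropylsilyl)oxy]phenyl}ethyl)oxan-4-yl]-2-hydroxy-6-methoxyphenyl}prop-2-en-1-one, via tethered silyl ether 27 (not isolated), via silyl triflate 28 (not isolated)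
Conditions: 26 (1.3 equiv), imidazole, DMAP (cat.), CH2Cl2, rt; filter, concentrate; then Me3SiOTf (1.5 equiv), 2,6-di-tert-butyl-4-methylpyridine, CH2Cl2, −78 → −45 °C; then aq. NaHCO3
Reagents that add atoms: none
Why: Silicon-tethered intramolecular C-arylation (ipso Friedel–Crafts aryl transfer to a cyclic oxocarbenium ion, a known route to 1,2-cis C-aryl glycosides): Me3SiOTf ionises either C2 epimer of the acetal, the silyloxy-activated aryl on the C3–O–Si tether attacks C2 through its silicon-bearing carbon via a five-membered transition state and is therefore delivered cis to the C3 oxygen, which is also the axial trajectory on the half-chair with the C3, C4 and C6 substituents equatorial, so the new C2 centre is set 2,3-cis and 2,6-trans before aqueous work-up cleaves the silyl triflate to the free C3 hydroxyl.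

Step 14
Reactants: 29 (2E)-3-{4-[(tert-butyldimethylsilyl)oxy]phenyl}-1-{4-[(tert-butyldimethylsilyl)oxy]-3-[(2S,3S,4S,6S)-2-{4-[(tert-butyldimethylsilyl)oxy]phenyl}-3-hydroxy-6-(2-{4-[(triisopropylsilyl)oxy]phenyl}ethyl)oxan-4-yl]-2-hydroxy-6-methoxyphenyl}prop-2-en-1-one
Product: 30 (2E)-1-{2,4-dihydroxy-3-[(2S,3S,4S,6S)-3-hydroxy-2-(4-hydroxyphenyl)-6-[2-(4-hydroxyphenyl)ethyl]oxan-4-yl]-6-methoxyphenyl}-3-(4-hydroxyphenyl)prop-2-en-1-one
Conditions: Bu4NF, AcOH (1:1), THF, 0 °C → rt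
Reagents that add atoms: none
Why: Fluoride-mediated cleavage of the four aryl silyl ethers under acetic acid buffering avoids both base (flavanone formation from the 2'-hydroxychalcone) and acid (ionisation of the 4-hydroxybenzylic C2 ether), so no stereocentre should be scrambled.

**Compound list**
1 | methyl 3-(4-hydroxyphenyl)propanoate | COC(=O)CCc1ccc(O)cc1 | starting material
2 | methyl 3-{4-[(triisopropylsilyl)oxy]phenyl}propanoate | COC(=O)CCc1ccc(O[Si](C(C)C)(C(C)C)C(C)C)cc1 | intermediate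
3 | diisobutylaluminium hemiacetal of 2 (O-aluminated 1-methoxy-3-arylpropan-1-ol) | COC(CCc1ccc(O[Si](C(C)C)(C(C)C)C(C)C)cc1)O[Al](CC(C)C)CC(C)C | intermediate (not isolated)
4 | 3-{4-[(triisopropylsilyl)oxy]phenyl}propanal | O=CCCc1ccc(O[Si](C(C)C)(C(C)C)C(C)C)cc1 | intermediate
5 | 1-(2,6-dihydroxy-4-methoxyphenyl)ethanone | CC(=O)c1c(O)cc(OC)cc1O | starting material
6 | 1-[4-methoxy-2,6-bis(methoxymethoxy)phenyl]ethanone | CC(=O)c1c(OCOC)cc(OC)cc1OCOC | intermediate
7 | potassium 1-[4-methoxy-2,6-bis(methoxymethoxy)phenyl]ethenolate | C=C([O-])c1c(OCOC)cc(OC)cc1OCOC.[K+] | intermediate (not isolated)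
8 | 1-[4-methoxy-2,6-bis(methoxymethoxy)phenyl]ethenyl trifluoromethanesulfonate | C=C(OS(=O)(=O)C(F)(F)F)c1c(OCOC)cc(OC)cc1OCOC | intermediate
9 | 2-[(E)-2-ethoxyethenyl]-4,4,5,5-tetramethyl-1,3,2-dioxaborolane | CCO/C=C/B1OC(C)(C)C(C)(C)O1 | starting material
10 | 2-[(3E)-4-ethoxybuta-1,3-dien-2-yl]-5-methoxy-1,3-bis(methoxymethoxy)benzene | CCO/C=C/C(=C)c1c(OCOC)cc(OC)cc1OCOC | intermediate
11 | (2S,6S)-2-ethoxy-4-[4-methoxy-2,6-bis(methoxymethoxy)phenyl]-6-(2-{4-[(triisopropylsilyl)oxy]phenyl}ethyl)-5,6-dihydro-2H-pyran | O1[C@H](OCC)C=C(c2c(OCOC)cc(OC)cc2OCOC)C[C@@H]1CCc1ccc(O[Si](C(C)C)(C(C)C)C(C)C)cc1 | intermediate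
12 | 3-boryl analogue of 13 (BH2 in place of the 3-hydroxyl, same configuration) | O1[C@H](OCC)[C@@H](B)[C@H](c2c(OCOC)cc(OC)cc2OCOC)C[C@@H]1CCc1ccc(O[Si](C(C)C)(C(C)C)C(C)C)cc1 | intermediate (not isolated)
13 | (2S,3S,4S,6S)-2-ethoxy-4-[4-methoxy-2,6-bis(methoxymethoxy)phenyl]-6-(2-{4-[(triisopropylsilyl)oxy]phenyl}ethyl)oxan-3-ol | O1[C@H](OCC)[C@@H](O)[C@H](c2c(OCOC)cc(OC)cc2OCOC)C[C@@H]1CCc1ccc(O[Si](C(C)C)(C(C)C)C(C)C)cc1 | intermediate
14 | 4-(methoxymethoxy)benzaldehyde | COCOc1ccc(C=O)cc1 | starting material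
15 | diethyl {2-[methoxy(methyl)amino]-2-oxoethyl}phosphonate | CCOP(=O)(CC(=O)N(C)OC)OCC | starting material
16 | sodium salt of the α-carbanion of 15 | CCOP(=O)([CH-]C(=O)N(C)OC)OCC.[Na+] | intermediate (not isolated)
17 | (2E)-N-methoxy-3-[4-(methoxymethoxy)phenyl]-N-methylprop-2-enamide | COCOc1ccc(/C=C/C(=O)N(C)OC)cc1 | intermediate
18 | O3-lithio, aryl-C3-lithio derivative of 13 (lithium alkoxide; aryllithium between OMOM and OMe) | O1[C@H](OCC)[C@@H](O[Li])[C@H](c2c(OCOC)c([Li])c(OC)cc2OCOC)C[C@@H]1CCc1ccc(O[Si](C(C)C)(C(C)C)C(C)C)cc1 | intermediate (not isolated)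
19 | tetrahedral lithium adduct of 18 and 17 (aryl–C(OLi)(NMeOMe)–CH=CH–aryl) | O1[C@H](OCC)[C@@H](O[Li])[C@H](c2c(OCOC)c(C(O[Li])(N(C)OC)/C=C/c3ccc(OCOC)cc3)c(OC)cc2OCOC)C[C@@H]1CCc1ccc(O[Si](C(C)C)(C(C)C)C(C)C)cc1 | intermediate (not isolated)
20 | (2E)-1-{3-[(2S,3S,4S,6S)-2-ethoxy-3-hydroxy-6-(2-{4-[(triisopropylsilyl)oxy]phenyl}ethyl)oxan-4-yl]-6-methoxy-2,4-bis(methoxymethoxy)phenyl}-3-[4-(methoxymethoxy)phenyl]prop-2-en-1-one | O1[C@H](OCC)[C@@H](O)[C@H](c2c(OCOC)c(C(=O)/C=C/c3ccc(OCOC)cc3)c(OC)cc2OCOC)C[C@@H]1CCc1ccc(O[Si](C(C)C)(C(C)C)C(C)C)cc1 | intermediate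
21 | (2E)-1-{3-[(3S,4S,6S)-2-ethoxy-3-hydroxy-6-(2-{4-[(triisopropylsilyl)oxy]phenyl}ethyl)oxan-4-yl]-2,4-dihydroxy-6-methoxyphenyl}-3-(4-hydroxyphenyl)prop-2-en-1-one, both C2 epimers | O1C(OCC)[C@@H](O)[C@H](c2c(O)c(C(=O)/C=C/c3ccc(O)cc3)c(OC)cc2O)C[C@@H]1CCc1ccc(O[Si](C(C)C)(C(C)C)C(C)C)cc1 | intermediate
22 | (2E)-3-{4-[(tert-butyldimethylsilyl)oxy]phenyl}-1-{4-[(tert-butyldimethylsilyl)oxy]-3-[(3S,4S,6S)-2-ethoxy-3-hydroxy-6-(2-{4-[(triisopropylsilyl)oxy]phenyl}ethyl)oxan-4-yl]-2-hydroxy-6-methoxyphenyl}prop-2-en-1-one, both C2 epimers | O1C(OCC)[C@@H](O)[C@H](c2c(O)c(C(=O)/C=C/c3ccc(O[Si](C)(C)C(C)(C)C)cc3)c(OC)cc2O[Si](C)(C)C(C)(C)C)C[C@@H]1CCc1ccc(O[Si](C(C)C)(C(C)C)C(C)C)cc1 | intermediate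
23 | (4-bromophenoxy)(tert-butyl)dimethylsilane | CC(C)(C)[Si](C)(C)Oc1ccc(Br)cc1 | starting material
24 | dichlorodimethylsilane | C[Si](C)(Cl)Cl | starting material
25 | {4-[(tert-butyldimethylsilyl)oxy]phenyl}magnesium bromide | CC(C)(C)[Si](C)(C)Oc1ccc([Mg]Br)cc1 | intermediate (not isolated)
26 | chloro{4-[(tert-butyldimethylsilyl)oxy]phenyl}dimethylsilane | CC(C)(C)[Si](C)(C)Oc1ccc([Si](C)(C)Cl)cc1 | intermediate
27 | 3-O-({4-[(tert-butyldimethylsilyl)oxy]phenyl}dimethylsilyl) ether of 22, both C2 epimers | O1C(OCC)[C@@H](O[Si](C)(C)c2ccc(O[Si](C)(C)C(C)(C)C)cc2)[C@H](c2c(O)c(C(=O)/C=C/c3ccc(O[Si](C)(C)C(C)(C)C)cc3)c(OC)cc2O[Si](C)(C)C(C)(C)C)C[C@@H]1CCc1ccc(O[Si](C(C)C)(C(C)C)C(C)C)cc1 | intermediate (not isolated)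
28 | 3-O-[dimethyl(trifluoromethanesulfonyloxy)silyl] ether of 29 | O1[C@@H](c2ccc(O[Si](C)(C)C(C)(C)C)cc2)[C@@H](O[Si](C)(C)OS(=O)(=O)C(F)(F)F)[C@H](c2c(O)c(C(=O)/C=C/c3ccc(O[Si](C)(C)C(C)(C)C)cc3)c(OC)cc2O[Si](C)(C)C(C)(C)C)C[C@@H]1CCc1ccc(O[Si](C(C)C)(C(C)C)C(C)C)cc1 | intermediate (not isolated)
29 | (2E)-3-{4-[(tert-butyldimethylsilyl)oxy]phenyl}-1-{4-[(tert-butyldimethylsilyl)oxy]-3-[(2S,3S,4S,6S)-2-{4-[(tert-butyldimethylsilyl)oxy]phenyl}-3-hydroxy-6-(2-{4-[(triisopropylsilyl)oxy]phenyl}ethyl)oxan-4-yl]-2-hydroxy-6-methoxyphenyl}prop-2-en-1-one | O1[C@@H](c2ccc(O[Si](C)(C)C(C)(C)C)cc2)[C@@H](O)[C@H](c2c(O)c(C(=O)/C=C/c3ccc(O[Si](C)(C)C(C)(C)C)cc3)c(OC)cc2O[Si](C)(C)C(C)(C)C)C[C@@H]1CCc1ccc(O[Si](C(C)C)(C(C)C)C(C)C)cc1 | intermediate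
30 | (2E)-1-{2,4-dihydroxy-3-[(2S,3S,4S,6S)-3-hydroxy-2-(4-hydroxyphenyl)-6-[2-(4-hydroxyphenyl)ethyl]oxan-4-yl]-6-methoxyphenyl}-3-(4-hydroxyphenyl)prop-2-en-1-one | COc1cc(O)c([C@@H]2C[C@H](CCc3ccc(O)cc3)O[C@@H](c3ccc(O)cc3)[C@H]2O)c(O)c1C(=O)/C=C/c1ccc(O)cc1 | target

**Step count and risks**

Total step count: 14. Longest linear sequence: 10 steps (5 → 30 through steps 3, 4, 5, 6, 7, 9, 10, 11, 13, 14).

Steps most likely to fail:

1. Step 13. The oxocarbenium ion may be intercepted intermolecularly before the silicon-bound aryl is delivered, the aryl may fail to leave silicon, or the kinetic axial aryl ether may re-ionise under the Lewis acid and epimerise at C2. Fallback (intermolecular organozinc C-arylation in place of tethered delivery), setting out from 22 and using Grignard reagent 25: 22 is silylated at the C3 hydroxyl and the remaining phenol with Et3SiOTf/2,6-lutidine (CH2Cl2, −40 °C) to give the bis(triethylsilyl) ether of 22 F1. Me3SiBr (CH2Cl2, 0 °C) converts its ethyl acetal into the C2 bromide of the bis(triethylsilyl) ether F2, used crude. Transmetalation of 25 with ZnBr2 gives bromo{4-[(tert-butyldimethylsilyl)oxy]phenyl}zinc F3, which should substitute the bromide in toluene/Bu2O by axial attack on the oxocarbenium ion (trans to the C6 chain, cis to the equatorial C3 silyloxy group) to give the bis(triethylsilyl) ether of 29 F4. The conditions of step 14, run longer so that the triethylsilyl ethers also fall, bring the route back at 30.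

2. Step 6. The perpendicular ortho,ortho'-disubstituted aryl may shield the reacting diene terminus, so that cycloaddition is slow, the acid-sensitive dienyl ether hydrolyses or oligomerises, and endo and enantioface selectivity erode. Fallback (the C3=C4 bond made by ring-closing metathesis instead of the two bonds of the cycloaddition), setting out from 8 and 4: Kumada coupling of 8 with Me3SiCH2MgCl (Pd(PPh3)4, THF) gives {2-[4-methoxy-2,6-bis(methoxymethoxy)phenyl]prop-2-en-1-yl}trimethylsilane F5. An enantioselective Hosomi–Sakurai allylation of 4 with it (TiF4/BINOL, the BINOL enantiomer being chosen to give the 3S alcohol; dilute HCl work-up) gives (3S)-5-[4-methoxy-2,6-bis(methoxymethoxy)phenyl]-1-{4-[(triisopropylsilyl)oxy]phenyl}hex-5-en-3-ol F6. Transacetalisation with acrolein diethyl acetal (PPTS, toluene) gives the 1-ethoxyprop-2-en-1-yl ether of the alcohol F7 as both acetal epimers. Ring-closing metathesis (second-generation Grubbs catalyst, RuCl2(PCy3)(SIMes)(=CHPh), CH2Cl2, 40 °C) closes the dihydropyran and returns the route at 11, together with the (2R,6S) epimer of 11 F8. F8 is separated and re-equilibrated (PPTS, EtOH), because only the cis acetal steers step 7 correctly.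

3. Step 9. Metalation may compete at other sites (silyl aryl ether, methoxymethyl CH2, benzylic C4–H), the dianion may form incompletely, or the hindered aryllithium may add in a conjugate sense to 17. Fallback (regiochemistry fixed by electrophilic substitution, metalation by halogen–metal exchange), setting out from 13: NBS (1.0 equiv, MeCN, −20 °C) should brominate only the most electron-rich ring at one of its two equivalent free positions to give (2S,3S,4S,6S)-4-[3-bromo-4-methoxy-2,6-bis(methoxymethoxy)phenyl]-2-ethoxy-6-(2-{4-[(triisopropylsilyl)oxy]phenyl}ethyl)oxan-3-ol F9. n-BuLi (1 equiv, for the hydroxyl) and then t-BuLi (2 equiv, THF, −78 °C) effect bromine–lithium exchange and bring the route back at 18, which is acylated with 17 as in step 9.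

**Further compounds**
F1 | step 13 | bis(triethylsilyl) ether of 22 (triethylsilyl on the C3 oxygen and on the remaining phenol; both C2 epimers) | O1C(OCC)[C@@H](O[Si](CC)(CC)CC)[C@H](c2c(O[Si](CC)(CC)CC)c(C(=O)/C=C/c3ccc(O[Si](C)(C)C(C)(C)C)cc3)c(OC)cc2O[Si](C)(C)C(C)(C)C)C[C@@H]1CCc1ccc(O[Si](C(C)C)(C(C)C)C(C)C)cc1
F2 | step 13 | C2 bromide of the bis(triethylsilyl) ether (bromine in place of ethoxy; both C2 epimers) | O1C(Br)[C@@H](O[Si](CC)(CC)CC)[C@H](c2c(O[Si](CC)(CC)CC)c(C(=O)/C=C/c3ccc(O[Si](C)(C)C(C)(C)C)cc3)c(OC)cc2O[Si](C)(C)C(C)(C)C)C[C@@H]1CCc1ccc(O[Si](C(C)C)(C(C)C)C(C)C)cc1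
F3 | step 13 | bromo{4-[(tert-butyldimethylsilyl)oxy]phenyl}zinc | CC(C)(C)[Si](C)(C)Oc1ccc([Zn]Br)cc1
F4 | step 13 | bis(triethylsilyl) ether of 29 (triethylsilyl on the C3 oxygen and on the remaining phenol) | O1[C@@H](c2ccc(O[Si](C)(C)C(C)(C)C)cc2)[C@@H](O[Si](CC)(CC)CC)[C@H](c2c(O[Si](CC)(CC)CC)c(C(=O)/C=C/c3ccc(O[Si](C)(C)C(C)(C)C)cc3)c(OC)cc2O[Si](C)(C)C(C)(C)C)C[C@@H]1CCc1ccc(O[Si](C(C)C)(C(C)C)C(C)C)cc1
F5 | step 6 | {2-[4-methoxy-2,6-bis(methoxymethoxy)phenyl]prop-2-en-1-yl}trimethylsilane | C=C(C[Si](C)(C)C)c1c(OCOC)cc(OC)cc1OCOC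
F6 | step 6 | (3S)-5-[4-methoxy-2,6-bis(methoxymethoxy)phenyl]-1-{4-[(triisopropylsilyl)oxy]phenyl}hex-5-en-3-ol | C=C(c1c(OCOC)cc(OC)cc1OCOC)C[C@@H](O)CCc1ccc(O[Si](C(C)C)(C(C)C)C(C)C)cc1
F7 | step 6 | 1-ethoxyprop-2-en-1-yl ether of F6 (mixed acrolein acetal; both acetal epimers) | C=C(c1c(OCOC)cc(OC)cc1OCOC)C[C@@H](OC(OCC)C=C)CCc1ccc(O[Si](C(C)C)(C(C)C)C(C)C)cc1
F8 | step 6 | (2R,6S)-2-ethoxy-4-[4-methoxy-2,6-bis(methoxymethoxy)phenyl]-6-(2-{4-[(triisopropylsilyl)oxy]phenyl}ethyl)-5,6-dihydro-2H-pyran | O1[C@@H](OCC)C=C(c2c(OCOC)cc(OC)cc2OCOC)C[C@@H]1CCc1ccc(O[Si](C(C)C)(C(C)C)C(C)C)cc1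
F9 | step 9 | (2S,3S,4S,6S)-4-[3-bromo-4-methoxy-2,6-bis(methoxymethoxy)phenyl]-2-ethoxy-6-(2-{4-[(triisopropylsilyl)oxy]phenyl}ethyl)oxan-3-ol | O1[C@H](OCC)[C@@H](O)[C@H](c2c(OCOC)c(Br)c(OC)cc2OCOC)C[C@@H]1CCc1ccc(O[Si](C(C)C)(C(C)C)C(C)C)cc1
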